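**Plan**

- Retrosynthesis: the ring A–CH2 bond is cut first (Mannich-base elimination–addition), then the two aryl–CO bonds of the butanoyl groups on rings B and C, then c6–c1 and c2–c3 of ring C (ring C: c1 CH2 bridge, c2 OH, c3 Me, c4 OMe, c5 butanoyl, c6 OH).
- Enabling feature: ring C is a hexasubstituted benzene whose c2 and c6 oxygens are meta and flank the bridge carbon c1, with c3–Me next to c4–OMe. A 2-methyl-3-methoxy vinylketene (c6, c3, c4, c5) and an ynol silyl ether carrying the ring B benzyl arm (c1, c2) assemble exactly this pattern, each oxygen coming from a different source.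
- Forward: ring B (phloroglucinol tribenzyl ether) is extended to an arylacetate and then to a siloxyalkyne; a methoxycyclobutenone is made from methylketene and ethoxyethyne; the benzannulation builds ring C on the CH2 arm.
- Then both ring C oxygens are levelled to benzyl ethers, each ring takes one butanoyl group, hydrogenolysis frees the phenols, and ring A (butyrylfilicinic acid from phloroglucinol) is joined last through its Mannich base.
- Stereochemistry: the target has no stereocentre and no stereogenic double bond; the stereo elements met on the way (racemic sp3 carbons of two cyclobutenones, the geometry of a dienylketene) are transient and vanish on enolisation or aromatisation.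

Key step: step 7

Remark: the SMILES is taken as the definition of the target (tautomers drawn as given), and 1,3,5-tris(benzyloxy)benzene 1 is taken as the purchasable tribenzyl ether of phloroglucinol.

**Route**

Step 1
Reactants: 1 1,3,5-tris(benzyloxy)benzene
Product: 2 2-bromo-1,3,5-tris(benzyloxy)benzene
Conditions: NBS (1.0 equiv), CH2Cl2, −78 → 0 °C, dark
Reagents that add atoms: N-bromosuccinimide, O=C1CCC(=O)N1Br
Why: Electrophilic aromatic bromination; the three ring C–H positions of the symmetrical triether are equivalent, and one equivalent of NBS at low temperature should stop at the monobromide.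

Step 2
Reactants: 2 2-bromo-1,3,5-tris(benzyloxy)benzene
Product: 3 ethyl [2,4,6-tris(benzyloxy)phenyl]acetate
Conditions: BrZnCH2CO2Et (from BrCH2CO2Et and Zn dust, THF), Pd(dba)2 [bis(dibenzylideneacetone)palladium, zerovalent palladium] 2 mol %, XPhos 4 mol %, THF, 60 °C
Reagents that add atoms: ethyl bromoacetate, CCOC(=O)CBr (used as its zinc reagent bromo(2-ethoxy-2-oxoethyl)zinc, CCOC(=O)C[Zn]Br)
Why: Negishi-type cross-coupling of a Reformatsky reagent (palladium-catalysed α-arylation of a zinc ester enolate); the bulky electron-rich biarylphosphine should allow oxidative addition into the hindered, electron-rich C–Br bond, and the neutral zinc enolate leaves the benzyl ethers untouched.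

Step 3
Reactants: 3 ethyl [2,4,6-tris(benzyloxy)phenyl]acetate
Product: 6 triisopropyl({3-[2,4,6-tris(benzyloxy)phenyl]prop-1-yn-1-yl}oxy)silane, via lithium dibromoenolate 4 (not isolated), via lithium ynolate 5 (not isolated)
Conditions: CH2Br2, LiTMP (lithium 2,2,6,6-tetramethylpiperidide), THF, −78 °C; n-BuLi, −78 → 0 °C; TIPSCl, −78 °C → rt; non-aqueous work-up
Reagents that add atoms: dibromomethane, BrCBr; chlorotri(propan-2-yl)silane, CC(C)[Si](Cl)(C(C)C)C(C)C
Why: Kowalski ester homologation intercepted at the ynolate: LiCHBr2 adds to the ester, enolate 4 undergoes bromine–lithium exchange and 1,2-shift to ynolate 5, and the bulky TIPSCl should silylate 5 on oxygen and not on carbon.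

Step 4
Reactants: 7 propanoyl chloride; 8 ethoxyethyne
Product: 10 3-ethoxy-4-methylcyclobut-2-en-1-one (racemic), via methylketene 9 (not isolated)
Conditions: Et3N, Et2O, 0 °C → rt, 7 added slowly to an excess of 8
Reagents that add atoms: none
Why: Dehydrochlorination to an aldoketene followed by regioselective ketene–ynol ether [2+2] cycloaddition, in which the nucleophilic terminal carbon of 8 bonds to the ketene carbonyl carbon; the excess of 8 should outrun ketene dimerisation, and the racemic ring stereocentre is erased in step 5.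

Step 5
Reactants: 10 3-ethoxy-4-methylcyclobut-2-en-1-one
Product: 11 3-hydroxy-2-methylcyclobut-2-en-1-one (enol of 2-methylcyclobutane-1,3-dione)
Conditions: 2 M HCl (aq), THF, 0 °C → rt
Reagents that add atoms: water, O
Why: Acid hydrolysis of a vinylogous ester (enol ether hydrolysis); the dione should rest as its symmetric enol, in which the former stereocentre is sp2.

Step 6
Reactants: 11 3-hydroxy-2-methylcyclobut-2-en-1-one
Product: 12 3-methoxy-2-methylcyclobut-2-en-1-one
Conditions: CH2N2, Et2O, 0 °C
Reagents that add atoms: diazomethane, C=[N+]=[N-]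
Why: O-methylation of a vinylogous carboxylic acid with diazomethane; both enol oxygens of 11 are equivalent, so a single vinylogous methyl ester with the methyl group on C2 should result.

Step 7
Reactants: 12 3-methoxy-2-methylcyclobut-2-en-1-one; 6 triisopropyl({3-[2,4,6-tris(benzyloxy)phenyl]prop-1-yn-1-yl}oxy)silane
Product: 17 5-methoxy-4-methyl-3-[(triisopropylsilyl)oxy]-2-[2,4,6-tris(benzyloxy)benzyl]phenol, via vinylketene 13 (not isolated), via vinylcyclobutenone 14 (not isolated), via dienylketene 15 (not isolated), via cyclohexadienone 16 (not isolated)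
Conditions: 12 (1.3 equiv), PhMe (0.5 M), 80 → 110 °C, sealed tube
Reagents that add atoms: none
Why: Heating opens cyclobutenone 12 by conrotatory 4π electrocyclic ring opening to vinylketene 13, whose carbonyl carbon is attacked by the electron-rich, arm-bearing carbon of siloxyalkyne 6 in a polar [2+2] cycloaddition that forms c6–c1 and c3–c2 and gives vinylcyclobutenone 14. A second 4π opening gives dienylketene 15, which closes ring C by thermal disrotatory 6π electrocyclisation (re-forming c5–c6) to dienone 16, and tautomerisation delivers phenol 17. The closest known reaction is the Danheiser benzannulation of cyclobutenones with (trialkylsilyl)oxyalkynes to resorcinol monosilyl ethers. No stereocentre survives: the quaternary carbon of 14 is racemic and becomes sp2, and the two geometries of 15 interconvert through reversible ring closure to 14, so that only the cyclisable E isomer is drained. The selectivity needed is the [2+2] regiochemistry, secured by the polarisation of the ynol silyl ether (nucleophilic at the carbon remote from oxygen); it places c6–OH (ketene oxygen), c2–OTIPS (alkyne oxygen) and c4–OMe (cyclobutenone) as three distinct oxygens and leaves c5, the former CH2 of 12, as the only unsubstituted ring carbon. The benzyl ethers are thermally inert, and release of strain from both four-membered rings drives the cascade.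

Step 8
Reactants: 17 5-methoxy-4-methyl-3-[(triisopropylsilyl)oxy]-2-[2,4,6-tris(benzyloxy)benzyl]phenol
Product: 19 1,3-bis(benzyloxy)-5-methoxy-4-methyl-2-[2,4,6-tris(benzyloxy)benzyl]benzene, via resorcinol 18 (not isolated)
Conditions: Bu4NF, THF, 0 °C; then BnBr, K2CO3, DMF, rt
Reagents that add atoms: benzyl bromide, BrCc1ccccc1
Why: Fluoride desilylation followed in the same flask by Williamson etherification of both ring C phenoxides, which K2CO3 in DMF should direct to oxygen; c5 is thereby left as the only free carbon of an activated trialkoxy ring, and all five protecting groups can later fall in one hydrogenolysis.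

Step 9
Reactants: 19 1,3-bis(benzyloxy)-5-methoxy-4-methyl-2-[2,4,6-tris(benzyloxy)benzyl]benzene
Product: 20 1-{2,4-bis(benzyloxy)-3-[2,4,6-tris(benzyloxy)-3-butanoylbenzyl]-6-methoxy-5-methylphenyl}butan-1-one
Conditions: PrCO2H (3 equiv), (CF3CO)2O (4 equiv), CH2Cl2, 0 °C → rt
Reagents that add atoms: butanoic acid, CCCC(=O)O
Why: Friedel–Crafts acylation by the mixed butanoic trifluoroacetic anhydride (the trifluoroacetic anhydride-promoted acylation of phloroglucinol triethers), in which ring C can react only at c5 and ring B, whose two free positions are equivalent, is deactivated by its first acyl group, so that each ring should take exactly one butanoyl group without a metal Lewis acid that could cleave benzyl ethers.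

Step 10
Reactants: 20 1-{2,4-bis(benzyloxy)-3-[2,4,6-tris(benzyloxy)-3-butanoylbenzyl]-6-methoxy-5-methylphenyl}butan-1-one
Product: 21 1-{3-[(3-butanoyl-2,4,6-trihydroxyphenyl)methyl]-2,4-dihydroxy-6-methoxy-5-methylphenyl}butan-1-one
Conditions: H2 (1 atm), Pd/C (palladium on carbon, 10 wt %), EtOAc–MeOH, rt
Reagents that add atoms: none
Why: Catalytic hydrogenolysis of the five benzyl ethers; the di-ortho-substituted aryl ketones, the aryl methyl ether and the diarylmethane are expected to survive if the reaction is stopped at the calculated hydrogen uptake.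

Step 11
Reactants: 22 phloroglucinol; 23 butanoyl chloride
Product: 24 1-(2,4,6-trihydroxyphenyl)butan-1-one
Conditions: AlCl3, PhNO2–CH2Cl2, 0 °C → rt
Reagents that add atoms: none
Why: Friedel–Crafts C-acylation of phloroglucinol, self-limiting because the chelated acyl group deactivates the ring towards a second acylation.

Step 12
Reactants: 24 1-(2,4,6-trihydroxyphenyl)butan-1-one
Product: 25 2-butanoyl-3,5-dihydroxy-6,6-dimethylcyclohexa-2,4-dien-1-one (butyrylfilicinic acid)
Conditions: NaOMe (3 equiv), MeI (2.2 equiv), MeOH, 0 °C → rt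
Reagents that add atoms: iodomethane, CI
Why: Dearomatising geminal C-methylation of an acylphloroglucinol phenolate (the classical entry to filicinic acids), in which the second methyl group should enter the carbon that already bears one, the product being separated from under- and over-methylated material.

Step 13
Reactants: 25 2-butanoyl-3,5-dihydroxy-6,6-dimethylcyclohexa-2,4-dien-1-one
Product: 26 2-butanoyl-4-[(dimethylamino)methyl]-3,5-dihydroxy-6,6-dimethylcyclohexa-2,4-dien-1-one
Conditions: CH2(NMe2)2 (1.5 equiv), CH2Cl2, 0 °C → rt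
Reagents that add atoms: N,N,N',N'-tetramethylmethanediamine, CN(C)CN(C)C
Why: Mannich aminomethylation with an aminal: the acidic triketone protonates the aminal, and the dimethyl(methylidene)ammonium ion released is captured by the only C–H nucleophilic ring carbon, the one between the two enolic carbons.

Step 14
Reactants: 21 1-{3-[(3-butanoyl-2,4,6-trihydroxyphenyl)methyl]-2,4-dihydroxy-6-methoxy-5-methylphenyl}butan-1-one; 26 2-butanoyl-4-[(dimethylamino)methyl]-3,5-dihydroxy-6,6-dimethylcyclohexa-2,4-dien-1-one
Product: 28 2-butanoyl-4-{[3-butanoyl-5-(3-butanoyl-2,6-dihydroxy-4-methoxy-5-methylbenzyl)-2,4,6-trihydroxyphenyl]methyl}-3,5-dihydroxy-6,6-dimethylcyclohexa-2,4-dien-1-one (target), via methylene trione 27 (not isolated)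
Conditions: 26 (1.2 equiv), MeCN, 60 °C, N2 sweep
Reagents that add atoms: none
Why: Mannich-base elimination–addition: loss of dimethylamine from 26 gives the exocyclic enone 27, which is trapped by Friedel–Crafts-type conjugate (Michael) addition of the single unsubstituted aromatic carbon of 21, on ring B, the way methylene-bridged acylphloroglucinols are joined; preforming 26 avoids the statistical mixture of a three-component formaldehyde condensation.

**Compound list**

1 | 1,3,5-tris(benzyloxy)benzene | c1ccc(COc2cc(OCc3ccccc3)cc(OCc3ccccc3)c2)cc1 | starting material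
2 | 2-bromo-1,3,5-tris(benzyloxy)benzene | Brc1c(OCc2ccccc2)cc(OCc2ccccc2)cc1OCc1ccccc1 | intermediate
3 | ethyl [2,4,6-tris(benzyloxy)phenyl]acetate | CCOC(=O)Cc1c(OCc2ccccc2)cc(OCc2ccccc2)cc1OCc1ccccc1 | intermediate
4 | lithium 1,1-dibromo-3-[2,4,6-tris(benzyloxy)phenyl]prop-1-en-2-olate | [Li]OC(Cc1c(OCc2ccccc2)cc(OCc2ccccc2)cc1OCc1ccccc1)=C(Br)Br | intermediate
5 | lithium 3-[2,4,6-tris(benzyloxy)phenyl]prop-1-yn-1-olate | [Li]OC#CCc1c(OCc2ccccc2)cc(OCc2ccccc2)cc1OCc1ccccc1 | intermediate
6 | triisopropyl({3-[2,4,6-tris(benzyloxy)phenyl]prop-1-yn-1-yl}oxy)silane | CC(C)[Si](OC#CCc1c(OCc2ccccc2)cc(OCc2ccccc2)cc1OCc1ccccc1)(C(C)C)C(C)C | intermediate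
7 | propanoyl chloride | CCC(=O)Cl | starting material
8 | ethoxyethyne | CCOC#C | starting material
9 | methylketene (prop-1-en-1-one) | CC=C=O | intermediate
10 | 3-ethoxy-4-methylcyclobut-2-en-1-one (racemic) | CCOC1=CC(=O)C1C | intermediate
11 | 3-hydroxy-2-methylcyclobut-2-en-1-one (enol of 2-methylcyclobutane-1,3-dione) | CC1=C(O)CC1=O | intermediate
12 | 3-methoxy-2-methylcyclobut-2-en-1-one | COC1=C(C)C(=O)C1 | intermediate
13 | 3-methoxy-2-methylbuta-1,3-dien-1-one | C=C(OC)C(C)=C=O | intermediate
14 | 4-(1-methoxyethenyl)-4-methyl-3-[(triisopropylsilyl)oxy]-2-[2,4,6-tris(benzyloxy)benzyl]cyclobut-2-en-1-one (racemic) | C=C(OC)C1(C)C(=O)C(Cc2c(OCc3ccccc3)cc(OCc3ccccc3)cc2OCc2ccccc2)=C1O[Si](C(C)C)(C(C)C)C(C)C | intermediate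
15 | (3E)-5-methoxy-4-methyl-3-[(triisopropylsilyl)oxy]-2-[2,4,6-tris(benzyloxy)benzyl]hexa-1,3,5-trien-1-one | C=C(OC)\C(C)=C(O[Si](C(C)C)(C(C)C)C(C)C)/C(Cc1c(OCc2ccccc2)cc(OCc2ccccc2)cc1OCc1ccccc1)=C=O | intermediate
16 | 5-methoxy-4-methyl-3-[(triisopropylsilyl)oxy]-2-[2,4,6-tris(benzyloxy)benzyl]cyclohexa-2,4-dien-1-one | COC1=C(C)C(O[Si](C(C)C)(C(C)C)C(C)C)=C(Cc2c(OCc3ccccc3)cc(OCc3ccccc3)cc2OCc2ccccc2)C(=O)C1 | intermediate
17 | 5-methoxy-4-methyl-3-[(triisopropylsilyl)oxy]-2-[2,4,6-tris(benzyloxy)benzyl]phenol | Cc1c(OC)cc(O)c(Cc2c(OCc3ccccc3)cc(OCc3ccccc3)cc2OCc2ccccc2)c1O[Si](C(C)C)(C(C)C)C(C)C | intermediate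
18 | 5-methoxy-4-methyl-2-[2,4,6-tris(benzyloxy)benzyl]benzene-1,3-diol | Cc1c(OC)cc(O)c(Cc2c(OCc3ccccc3)cc(OCc3ccccc3)cc2OCc2ccccc2)c1O | intermediate
19 | 1,3-bis(benzyloxy)-5-methoxy-4-methyl-2-[2,4,6-tris(benzyloxy)benzyl]benzene | Cc1c(OC)cc(OCc2ccccc2)c(Cc2c(OCc3ccccc3)cc(OCc3ccccc3)cc2OCc2ccccc2)c1OCc1ccccc1 | intermediate
20 | 1-{2,4-bis(benzyloxy)-3-[2,4,6-tris(benzyloxy)-3-butanoylbenzyl]-6-methoxy-5-methylphenyl}butan-1-one | CCCC(=O)c1c(OC)c(C)c(OCc2ccccc2)c(Cc2c(OCc3ccccc3)cc(OCc3ccccc3)c(C(=O)CCC)c2OCc2ccccc2)c1OCc1ccccc1 | intermediate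
21 | 1-{3-[(3-butanoyl-2,4,6-trihydroxyphenyl)methyl]-2,4-dihydroxy-6-methoxy-5-methylphenyl}butan-1-one | CCCC(=O)c1c(OC)c(C)c(O)c(Cc2c(O)cc(O)c(C(=O)CCC)c2O)c1O | intermediate
22 | phloroglucinol | Oc1cc(O)cc(O)c1 | starting material
23 | butanoyl chloride | CCCC(=O)Cl | starting material
24 | 1-(2,4,6-trihydroxyphenyl)butan-1-one | CCCC(=O)c1c(O)cc(O)cc1O | intermediate
25 | 2-butanoyl-3,5-dihydroxy-6,6-dimethylcyclohexa-2,4-dien-1-one (butyrylfilicinic acid) | CCCC(=O)C1=C(O)C=C(O)C(C)(C)C1=O | intermediate
26 | 2-butanoyl-4-[(dimethylamino)methyl]-3,5-dihydroxy-6,6-dimethylcyclohexa-2,4-dien-1-one | CCCC(=O)C1=C(O)C(CN(C)C)=C(O)C(C)(C)C1=O | intermediate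
27 | 2-butanoyl-3-hydroxy-6,6-dimethyl-4-methylidenecyclohex-2-ene-1,5-dione | CCCC(=O)C1=C(O)C(=C)C(=O)C(C)(C)C1=O | intermediate
28 | 2-butanoyl-4-{[3-butanoyl-5-(3-butanoyl-2,6-dihydroxy-4-methoxy-5-methylbenzyl)-2,4,6-trihydroxyphenyl]methyl}-3,5-dihydroxy-6,6-dimethylcyclohexa-2,4-dien-1-one | CCCC(=O)C1=C(O)C(Cc2c(O)c(Cc3c(O)c(C)c(OC)c(C(=O)CCC)c3O)c(O)c(C(=O)CCC)c2O)=C(O)C(C)(C)C1=O | target

**Step count and risks**

Total: 14 steps. Longest linear sequence: 8 steps (steps 1, 2, 3, 7, 8, 9, 10, 14; the cyclobutenone branch, steps 4, 5, 6 followed by 7–10 and 14, is equally long).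

Step 7 (key step). The push–pull stabilised methoxycyclobutenone 12 may open too slowly, so that at the temperature required siloxyalkyne 6 isomerises or oligomerises first, or the new phenol is acylated by further vinylketene. The fallback sets out from 6 and returns to the route at 17; it generates the same vinylketene 13 at room temperature by photochemical Wolff rearrangement. Methyl vinyl ether is lithiated with t-BuLi (THF, −78 → 0 °C) to (1-methoxyethenyl)lithium F1, which is acylated with N-methoxy-N-methylpropanamide to 2-methoxypent-1-en-3-one F2. LiN(SiMe3)2 and 2,2,2-trifluoroethyl trifluoroacetate convert it into crude 1,1,1-trifluoro-5-methoxy-3-methylhex-5-ene-2,4-dione F3, and methanesulfonyl azide with Et3N and water in MeCN should effect detrifluoroacetylative diazo transfer to 2-diazo-4-methoxypent-4-en-3-one F4. Irradiation of F4 together with 6 in ClCH2CH2Cl at about 350 nm through Pyrex, where the benzyl ethers do not absorb, expels nitrogen; the methoxyvinyl group migrates and 13 is intercepted by 6 through 14, 15 and 16 as in step 7. Brief warming to 80 °C should complete the cascade to 17.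

Step 3. The arylacetate may be enolised by LiCHBr2 or LiTMP instead of being attacked at the carbonyl group, deprotonation at the benzylic carbon of the dibromoketone may divert the rearrangement, and the siloxyalkyne may hydrolyse during isolation. The fallback sets out from 2, replaces steps 2 and 3, and returns at 6; it reaches the ynolate by oxidation of an acetylide. Bromide 2 is converted with Mg in THF into bromo[2,4,6-tris(benzyloxy)phenyl]magnesium F5, which is coupled with methoxyallene under catalysis by CuBr (monovalent copper; SN2′ displacement of methoxide) to give 1,3,5-tris(benzyloxy)-2-(prop-2-yn-1-yl)benzene F6. Deprotonation with n-BuLi gives {3-[2,4,6-tris(benzyloxy)phenyl]prop-1-yn-1-yl}lithium F7, and oxidation with t-BuOOLi (from t-BuOOH and LiN(SiMe3)2, THF, −78 → 0 °C) should give the same ynolate 5, which is silylated with TIPSCl to 6.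

Step 14. The liberated amine may promote exchange of the methylene bridges by retro-Michael cleavage and re-addition, and retro-Mannich loss of the iminium ion from 26 may lead to homocoupling of ring A. The fallback sets out from 21 and returns at 28; it reverses the polarity of the union, so that ring A acts only as a nucleophile. Compound 21 is aminomethylated at the free ring B carbon with CH2(NMe2)2 to 1-{3-[(3-butanoyl-5-[(dimethylamino)methyl]-2,4,6-trihydroxyphenyl)methyl]-2,4-dihydroxy-6-methoxy-5-methylphenyl}butan-1-one F8. On warming with butyrylfilicinic acid 25 in dioxane, F8 should lose dimethylamine to the ring B quinone methide 2-butanoyl-4-[(3-butanoyl-2,6-dihydroxy-4-methoxy-5-methylphenyl)methyl]-3,5-dihydroxy-6-methylidenecyclohexa-2,4-dien-1-one F9, which is captured at the enol carbon of 25 to give 28.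

**Further compounds**

F1 | step 7 | (1-methoxyethenyl)lithium | [Li]C(OC)=C
F2 | step 7 | 2-methoxypent-1-en-3-one | CCC(=O)C(OC)=C
F3 | step 7 | 1,1,1-trifluoro-5-methoxy-3-methylhex-5-ene-2,4-dione (racemic) | C=C(OC)C(=O)C(C)C(=O)C(F)(F)F
F4 | step 7 | 2-diazo-4-methoxypent-4-en-3-one | C=C(OC)C(=O)C(C)=[N+]=[N-]
F5 | step 3 | bromo[2,4,6-tris(benzyloxy)phenyl]magnesium | Br[Mg]c1c(OCc2ccccc2)cc(OCc2ccccc2)cc1OCc1ccccc1
F6 | step 3 | 1,3,5-tris(benzyloxy)-2-(prop-2-yn-1-yl)benzene | C#CCc1c(OCc2ccccc2)cc(OCc2ccccc2)cc1OCc1ccccc1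
F7 | step 3 | {3-[2,4,6-tris(benzyloxy)phenyl]prop-1-yn-1-yl}lithium | [Li]C#CCc1c(OCc2ccccc2)cc(OCc2ccccc2)cc1OCc1ccccc1
F8 | step 14 | 1-{3-[(3-butanoyl-5-[(dimethylamino)methyl]-2,4,6-trihydroxyphenyl)methyl]-2,4-dihydroxy-6-methoxy-5-methylphenyl}butan-1-one | CCCC(=O)c1c(OC)c(C)c(O)c(Cc2c(O)c(CN(C)C)c(O)c(C(=O)CCC)c2O)c1O
F9 | step 14 | 2-butanoyl-4-[(3-butanoyl-2,6-dihydroxy-4-methoxy-5-methylphenyl)methyl]-3,5-dihydroxy-6-methylidenecyclohexa-2,4-dien-1-one | CCCC(=O)c1c(OC)c(C)c(O)c(CC2=C(O)C(=C)C(=O)C(C(=O)CCC)=C2O)c1O
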